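**Plan**

- Cuts: ring D at C2'–C1' (C6'–H then set by ketonisation); the C6'–C5' bond to methyl semisquarate; ring C at C12–C1' and C6'–C15, plus the C13–C16 methyl bond; the abietane C13–C14 bond, which turns abietic acid into the labdane half.
- Enabling feature: ring D (C1'–C6') is a 2-methoxycyclohex-2-ene-1,4-dione (C2'=O, C3'=C4'–OMe, C5'=O) fused to ring C at quaternary C1' and at C6'–H. It is the keto tautomer, unable to aromatise, of what a 4-alkenyl-4-hydroxy-3-methoxycyclobutenone gives on ring expansion.
- Forward order: rings A/B come from abietic acid and are trimmed to a vinyl ketone; the chromone comes from noreugenin as a nitroalkene; ring C is closed by an amine-catalysed double Michael addition; methyl semisquarate is attached at C6'; ring D is closed last by thermal ring expansion; two deprotections follow.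
- Stereochemistry: C4, C5, C9, C10 from abietic acid; C7 by Luche reduction of an exocyclic enone; C12 by the chiral primary amine catalyst; C1' by C12 (bond formation anti to the labdanylmethyl arm); C6' by ketonisation to the cis-fused dione.

Key step: step 22

Remark: noreugenin (5,7-dihydroxy-2-methylchromone) is taken as a purchasable starting material.
Remark: labdane numbering is used from compound 4 on (abietane C14 becomes labdane C17); ring D carbons are C1'–C6'.
Remark: C1' and C6' in 22–24, C1' in 25 and the carbinol carbon in 30 are formed as mixtures and are left undefined, because all are erased later.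
Remark: deprotonated and metalated forms (enolates, nitronates, alkoxides, organochromium species) are treated as forms of their parent compound and carry no number.
Remark: the amine catalyst of step 15 is used as the pseudo-enantiomer that gives the C12 configuration drawn; the quinine- and quinidine-derived amines give opposite senses, and the first assay decides between them.

**Route**

Step 1
Reactants: 1 abietic acid
Product: 2 2-(trimethylsilyl)ethyl abietate
Conditions: HOCH2CH2SiMe3, PPh3, DIAD, THF, 0 °C to rt
Reagents that add atoms: 2-(trimethylsilyl)ethanol, OCC[Si](C)(C)C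
Why: Mitsunobu esterification activates the primary alcohol, so the hindered C4 carboxylate only has to act as an oxygen nucleophile and the acid-sensitive diene is left alone.

Step 2
Reactants: 2 2-(trimethylsilyl)ethyl abietate
Product: 4 seco-abietane keto enal (formyl group on C8 with C7=C8 and a 4-methyl-3-oxopentyl chain on C9), via cis-13,14-diol 3 (not isolated)
Conditions: OsO4 (2 mol%), NaIO4 (4 equiv), 2,6-lutidine, 1,4-dioxane/H2O, rt
Reagents that add atoms: sodium periodate, [Na+].[O-]I(=O)(=O)=O (terminal oxidant; both carbonyl oxygens, relayed by OsO4)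
Why: Lemieux–Johnson cleavage should attack the more accessible C13=C14 end of the heteroannular diene, and the enal that results is too electron-poor to be oxidised further.

Step 3
Reactants: 4 seco-abietane keto enal
Product: 5 allylic alcohol (17-hydroxy-labd-7-ene with the isopropyl ketone side chain)
Conditions: NaBH4, MeOH/CH2Cl2, −78 °C
Reagents that add atoms: none
Why: Chemoselective borohydride 1,2-reduction, since at −78 °C the aldehyde reacts far faster than the hindered isopropyl ketone.

Step 4
Reactants: 5 allylic alcohol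
Product: 7 7α,8α-epoxy-17-hydroxy isopropyl ester, via epoxy alcohol ketone 6 (not isolated)
Conditions: mCPBA (3.5 equiv), CH2Cl2, 0 °C then rt
Reagents that add atoms: 3-chloroperbenzoic acid, OOC(=O)c1cccc(Cl)c1
Why: Prilezhaev epoxidation of the trisubstituted alkene from the α face (away from the C10 methyl; this centre is erased in step 7) is followed in the same flask by Baeyer–Villiger oxidation, in which the secondary isopropyl group migrates in preference to the primary C12 methylene.

Step 5
Reactants: 7 epoxy alcohol isopropyl ester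
Product: 8 7α,8α-epoxy-17-iodide
Conditions: PPh3, I2, imidazole, CH2Cl2, 0 °C
Reagents that add atoms: iodine, II
Why: Appel-type iodination (Garegg–Samuelsson conditions) replaces the primary hydroxyl and leaves the epoxide intact.

Step 6
Reactants: 8 epoxy iodide
Product: 9 7α-hydroxy-14,15,16-trinorlabd-8(17)-ene diester
Conditions: Zn dust, EtOH, 70 °C
Reagents that add atoms: none
Why: Reductive ring opening of a 2,3-epoxy iodide (zinc insertion, then β-elimination onto the epoxide) moves the oxygen to C7 with retention of the epoxide C7 configuration and creates the exocyclic C8=C17 alkene.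

Step 7
Reactants: 9 7α-allylic alcohol
Product: 10 7-oxo-8(17)-ene (exocyclic enone)
Conditions: Dess–Martin periodinane, CH2Cl2, rt
Reagents that add atoms: none
Why: Dess–Martin oxidation of the axial allylic alcohol removes the wrong C7 configuration without touching the two esters.

Step 8
Reactants: 10 exocyclic enone
Product: 11 7β-hydroxy-8(17)-ene
Conditions: NaBH4, CeCl3·7H2O, MeOH, −78 °C
Reagents that add atoms: none
Why: Luche 1,2-reduction should deliver hydride axially from the α face of the 2-methylenecyclohexanone, so the equatorial 7β-alcohol of the target is set under substrate control.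

Step 9
Reactants: 11 7β-alcohol
Product: 12 7β-(tert-butyldimethylsilyloxy) isopropyl ester
Conditions: TBSOTf, 2,6-lutidine, CH2Cl2, −78 to 0 °C
Reagents that add atoms: tert-butyldimethylsilyl triflate, CC(C)(C)[Si](C)(C)OS(=O)(=O)C(F)(F)F
Why: Silylation with the silyl triflate protects the hindered secondary allylic alcohol for the base- and metal-mediated steps that follow.

Step 10
Reactants: 12 silyl ether isopropyl ester
Product: 14 vinyl ketone (7β-silyloxy-13-oxo-16-norlabda-8(17),14-dien-18-oate TMSE ester), via Weinreb amide 13 (not isolated)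
Conditions: MeNH(OMe)·HCl, i-PrMgCl, THF, −20 °C; then CH2=CHMgBr, −20 to 0 °C; inverse quench into cold 1 M HCl
Reagents that add atoms: vinylmagnesium bromide, C=C[Mg]Br; N,O-dimethylhydroxylamine hydrochloride, CNOC.Cl (its atoms stay only in 13)
Why: Weinreb amide formation from the unhindered isopropyl ester (the neopentyl-type C4 ester is inert) and Grignard addition to the chelated amide give the enone without over-addition; the acidic inverse quench keeps the liberated amine from adding to the vinyl ketone, which is used at once.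

Step 11
Reactants: 15 noreugenin
Product: 16 5,7-bis(methoxymethoxy)-2-methylchromone
Conditions: NaH, MOMCl, DMF, 0 °C to rt
Reagents that add atoms: chloromethyl methyl ether, COCCl
Why: Williamson-type O-alkylation of both phenoxides gives acetal protecting groups that withstand base, organometallic reagents and heat.

Step 12
Reactants: 16 bis-MOM 2-methylchromone
Product: 17 (E)-2-[2-(dimethylamino)ethenyl]-5,7-bis(methoxymethoxy)chromone
Conditions: Me2NCH(OMe)2, DMF, 120 °C
Reagents that add atoms: N,N-dimethylformamide dimethyl acetal, COC(OC)N(C)C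
Why: The C2 methyl group of a chromone is a vinylogous α-position and condenses with the amide acetal to the push–pull enamine (enamine formation at an activated methyl group).

Step 13
Reactants: 17 enamine
Product: 18 5,7-bis(methoxymethoxy)-4-oxo-4H-chromene-2-carbaldehyde
Conditions: NaIO4, THF/H2O, rt
Reagents that add atoms: sodium periodate, [Na+].[O-]I(=O)(=O)=O
Why: Oxidative cleavage of the electron-rich enamine double bond by periodate gives the aldehyde under neutral conditions; its carbon is the former 2-methyl carbon and the future C1'.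

Step 14
Reactants: 18 chromone-2-carbaldehyde
Product: 21 (E)-5,7-bis(methoxymethoxy)-2-(2-nitroethenyl)chromone, via nitro alcohol 19 (not isolated), via mesylate 20 (not isolated)
Conditions: MeNO2, Et3N (10 mol%), THF, 0 °C; then MsCl, Et3N, −20 to 0 °C
Reagents that add atoms: nitromethane, C[N+](=O)[O-]; methanesulfonyl chloride, CS(=O)(=O)Cl (its atoms stay only in 20)
Why: Henry addition to the electron-poor aldehyde and mesylation–elimination give the (E)-nitroalkene, which brings in C6' as a masked carbonyl carbon.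

Step 15
Reactants: 14 vinyl ketone; 21 nitroalkene
Product: 22 ring C nitro ketone (C13=O; C12 labdanylmethyl; C1' chromonyl; C6' nitro)
Conditions: 9-amino-9-deoxy-epi-quinine or 9-amino-9-deoxy-epi-quinidine (20 mol%, whichever delivers the 12S ketone), 2-fluorobenzoic acid (40 mol%), toluene, rt to 40 °C
Reagents that add atoms: none
Why: Amine-catalysed double Michael addition (formal [4+2] of an enone-derived 2-aminodiene with a nitroalkene): the primary amine turns 14 into a dienamine whose C12 adds to C1' of 21, the nitronate then closes ring C by 6-endo attack on the vinyl iminium at C15, and C12 is set by the catalyst-controlled face of the dienamine, while C1' and C6' are not controlled and need not be.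

Step 16
Reactants: 22 ring C nitro ketone
Product: 23 C13 enol triflate (C13=C14)
Conditions: KN(SiMe3)2 (2.2 equiv), THF, −78 °C; then PhNTf2; AcOH quench at −78 °C
Reagents that add atoms: N-phenylbis(trifluoromethanesulfonimide), O=S(=O)(N(c1ccccc1)S(=O)(=O)C(F)(F)F)C(F)(F)F
Why: Enol triflate formation under kinetic control: the first equivalent of base makes the nitronate (which also blocks retro-Michael ring opening), the second deprotonates the unhindered C14 methylene and not the C12 methine, and O-sulfonylation fixes the future C13=C14 position without touching C12.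

Step 17
Reactants: 23 C13 enol triflate
Product: 24 13-methyl alkene (C13(CH3)=C14) with C6' nitro
Conditions: Me4Sn, Pd(PPh3)4 (5 mol%), LiCl, DMF, 80 °C
Reagents that add atoms: tetramethylstannane, C[Sn](C)(C)C
Why: Stille coupling of the enol triflate under neutral conditions installs the C16 methyl group without disturbing the acidic nitro group or the chromone.

Step 18
Reactants: 24 nitro compound
Product: 25 ring C ketone (C6'=O next to C1'–H bearing the chromone)
Conditions: KOtBu, THF, 0 °C; then aqueous TiCl3, NH4OAc (pH 5–6), THF/H2O, rt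
Reagents that add atoms: water, O
Why: Reductive Nef reaction: the preformed nitronate is reduced by buffered TiCl3 and hydrolysed in the same medium to the C6' ketone at a pH that spares the MOM, silyl and ester groups.

Step 19
Reactants: 25 ring C ketone
Product: 26 C6' enol triflate (C6'(OTf)=C1'–chromonyl; 1,4-diene ring C)
Conditions: NaH, PhNTf2, THF/DMF, 0 °C to rt, under argon
Reagents that add atoms: N-phenylbis(trifluoromethanesulfonimide), O=S(=O)(N(c1ccccc1)S(=O)(=O)C(F)(F)F)C(F)(F)F
Why: C1'–H, flanked by the ketone and the vinylogous chromone carbonyl, is by far the most acidic proton, so enol triflate formation from this stabilised enolate is regioselective, and sulfonylation on the C6' oxygen keeps the γ-pyrone intact.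

Step 20
Reactants: 27 dimethyl squarate
Product: 29 methyl semisquarate (3-methoxycyclobut-3-ene-1,2-dione), via hydroxydimethoxycyclobutenone 28 (not isolated)
Conditions: LiAlH(OtBu)3, THF, −20 °C; then conc. HCl (cat.), CH2Cl2, rt
Reagents that add atoms: none
Why: Mono-reduction of one carbonyl group by the bulky hydride and acid-induced loss of methanol from the resulting hydroxy enol ether is the established route from squarate diesters to semisquarates.

Step 21
Reactants: 26 C6' enol triflate; 29 methyl semisquarate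
Product: 30 4-(cyclohexadienyl)-4-hydroxy-3-methoxycyclobutenone (carbinol epimers)
Conditions: CrCl2 (6 equiv), NiCl2 (2 mol%), 29 (3 equiv), degassed DMF, rt
Reagents that add atoms: none
Why: Proposed new method: a Nozaki–Hiyama–Kishi coupling is extended to a cyclobutenedione acceptor: nickel, reduced to the zerovalent state by CrCl2, inserts into the C6'–OTf bond, transmetalation gives an alkenylchromium species that tolerates the chromone and both esters, and this should add to the strained, aldehyde-like C2 carbonyl of 29 (the one flanked by C–OMe, since the C1 carbonyl is a deactivated vinylogous ester); the closest known reaction types are the NHK addition of alkenyl triflates to aldehydes and the 1,2-addition of alkenyllithium reagents to squarate esters at this same carbonyl.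

Step 22
Reactants: 30 4-alkenyl-4-hydroxycyclobutenone
Product: 33 fully protected dichrostachine E (7-O-TBS 5,7-di-O-MOM TMSE ester), via dienylketene 31 (not isolated), via dienol 32 (not isolated)
Conditions: degassed toluene (5 mM), 110 °C
Reagents that add atoms: none
Why: On heating, the cyclobutenone opens by thermal 4π conrotation with the hydroxyl turning outward, which places the ring C alkene inward on (Z)-dienylketene 31; disrotatory 6π electrocyclisation then joins the ketene carbon (C2') to C1' to give dienol 32, and ketonisation at C6' delivers the enedione, which is the Moore ring expansion of a 4-alkenyl-4-hydroxycyclobutenone, driven by loss of ring strain. Ring D closes in this 6π electrocyclic mode as a six-membered ring; the other termini within reach, the hydroxyl oxygen (lactonisation to a furanone) and C3 of the γ-pyrone (an 8π closure), are disfavoured by the outward rotation of OH and by the loss of chromone conjugation, which is the chemoselectivity the step needs. C1' is controlled by C12: allylic 1,2-strain with the chromone holds the C12 labdanylmethyl arm pseudo-axial over one face of the C6'=C1' bond, so the ketene carbon should bond to the opposite face and leave the chromone cis to C11. C6' is controlled in the ketonisation of 32: protonation on the face syn to the chromone gives the cis ring fusion, which is also expected to be the more stable arrangement for this angularly substituted dione, because C6'–H can epimerise next to C5'=O. As C1' becomes quaternary, 32 cannot tautomerise to a hydroquinone, so the non-aromatic 2-methoxy enedione is the end point, with the methoxy group on C4' as fixed in step 21.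

Step 23
Reactants: 33 fully protected dichrostachine E
Product: 34 5,7-di-O-MOM dichrostachine E (free C7 hydroxyl and C18 acid)
Conditions: Bu4NF, AcOH (1:1), THF, rt to 40 °C
Reagents that add atoms: none
Why: Fluoride cleaves the silyl ether and, by β-elimination of the 2-silylethyl group, the ester, in a buffered medium that should not enolise the enedione.

Step 24
Reactants: 34 5,7-di-O-MOM dichrostachine E
Product: 35 dichrostachine E
Conditions: HCl (2 M in MeOH), THF/MeOH, rt
Reagents that add atoms: none
Why: Acid-catalysed acetal exchange with methanol removes both aryl MOM ethers, and methanol as solvent cannot alter the C4' methyl enol ether.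

**Compound list**

1 | abietic acid | CC(C)C1=CC2=CC[C@@H]3[C@](C)(CCC[C@@]3(C)C(=O)O)[C@H]2CC1 | starting material
2 | 2-(trimethylsilyl)ethyl abietate | CC(C)C1=CC2=CC[C@@H]3[C@](C)(CCC[C@@]3(C)C(=O)OCC[Si](C)(C)C)[C@H]2CC1 | intermediate
3 | 2-(trimethylsilyl)ethyl 13,14-dihydroxyabiet-7-en-18-oate (cis-diol, drawn as the 13α,14α isomer; the face is without consequence) | CC(C)[C@@]1(O)[C@H](O)C2=CC[C@@H]3[C@](C)(CCC[C@@]3(C)C(=O)OCC[Si](C)(C)C)[C@H]2CC1 | intermediate (not isolated)
4 | 2-(trimethylsilyl)ethyl 13,14-dioxo-13,14-secoabiet-7-en-18-oate (keto enal) | O=CC1=CC[C@@H]2[C@](C)(CCC[C@@]2(C)C(=O)OCC[Si](C)(C)C)[C@H]1CCC(=O)C(C)C | intermediate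
5 | 2-(trimethylsilyl)ethyl 14-hydroxy-13-oxo-13,14-secoabiet-7-en-18-oate (allylic alcohol; the carbinol carbon is labdane C17) | OCC1=CC[C@@H]2[C@](C)(CCC[C@@]2(C)C(=O)OCC[Si](C)(C)C)[C@H]1CCC(=O)C(C)C | intermediate
6 | 7α,8α-epoxy-17-hydroxy isopropyl ketone, TMSE ester | OC[C@@]12O[C@@H]1C[C@@H]1[C@](C)(CCC[C@@]1(C)C(=O)OCC[Si](C)(C)C)[C@H]2CCC(=O)C(C)C | intermediate (not isolated)
7 | 7α,8α-epoxy-17-hydroxy-14,15,16-trinorlabdane-13,18-dioic acid 13-isopropyl 18-[2-(trimethylsilyl)ethyl] diester | OC[C@@]12O[C@@H]1C[C@@H]1[C@](C)(CCC[C@@]1(C)C(=O)OCC[Si](C)(C)C)[C@H]2CCC(=O)OC(C)C | intermediate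
8 | 7α,8α-epoxy-17-iodo-14,15,16-trinorlabdane-13,18-dioic acid 13-isopropyl 18-[2-(trimethylsilyl)ethyl] diester | IC[C@@]12O[C@@H]1C[C@@H]1[C@](C)(CCC[C@@]1(C)C(=O)OCC[Si](C)(C)C)[C@H]2CCC(=O)OC(C)C | intermediate
9 | 7α-hydroxy-14,15,16-trinorlabd-8(17)-ene-13,18-dioic acid 13-isopropyl 18-[2-(trimethylsilyl)ethyl] diester | C=C1[C@H](O)C[C@@H]2[C@](C)(CCC[C@@]2(C)C(=O)OCC[Si](C)(C)C)[C@H]1CCC(=O)OC(C)C | intermediate
10 | 7-oxo-14,15,16-trinorlabd-8(17)-ene-13,18-dioic acid 13-isopropyl 18-[2-(trimethylsilyl)ethyl] diester | C=C1C(=O)C[C@@H]2[C@](C)(CCC[C@@]2(C)C(=O)OCC[Si](C)(C)C)[C@H]1CCC(=O)OC(C)C | intermediate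
11 | 7β-hydroxy-14,15,16-trinorlabd-8(17)-ene-13,18-dioic acid 13-isopropyl 18-[2-(trimethylsilyl)ethyl] diester | C=C1[C@@H](O)C[C@@H]2[C@](C)(CCC[C@@]2(C)C(=O)OCC[Si](C)(C)C)[C@H]1CCC(=O)OC(C)C | intermediate
12 | 7β-(tert-butyldimethylsilyloxy)-14,15,16-trinorlabd-8(17)-ene-13,18-dioic acid 13-isopropyl 18-[2-(trimethylsilyl)ethyl] diester | C=C1[C@@H](O[Si](C)(C)C(C)(C)C)C[C@@H]2[C@](C)(CCC[C@@]2(C)C(=O)OCC[Si](C)(C)C)[C@H]1CCC(=O)OC(C)C | intermediate
13 | 13-(N-methoxy-N-methyl)amide of the C13 acid, 7β-OTBS, 18-TMSE ester (Weinreb amide) | C=C1[C@@H](O[Si](C)(C)C(C)(C)C)C[C@@H]2[C@](C)(CCC[C@@]2(C)C(=O)OCC[Si](C)(C)C)[C@H]1CCC(=O)N(C)OC | intermediate (not isolated)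
14 | 2-(trimethylsilyl)ethyl 7β-(tert-butyldimethylsilyloxy)-13-oxo-16-norlabda-8(17),14-dien-18-oate (vinyl ketone) | C=C1[C@@H](O[Si](C)(C)C(C)(C)C)C[C@@H]2[C@](C)(CCC[C@@]2(C)C(=O)OCC[Si](C)(C)C)[C@H]1CCC(=O)C=C | intermediate
15 | noreugenin (5,7-dihydroxy-2-methyl-4H-chromen-4-one) | Cc1cc(=O)c2c(O)cc(O)cc2o1 | starting material
16 | 5,7-bis(methoxymethoxy)-2-methyl-4H-chromen-4-one | Cc1cc(=O)c2c(OCOC)cc(OCOC)cc2o1 | intermediate
17 | (E)-2-[2-(dimethylamino)ethenyl]-5,7-bis(methoxymethoxy)-4H-chromen-4-one | CN(C)/C=C/c1cc(=O)c2c(OCOC)cc(OCOC)cc2o1 | intermediate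
18 | 5,7-bis(methoxymethoxy)-4-oxo-4H-chromene-2-carbaldehyde | O=Cc1cc(=O)c2c(OCOC)cc(OCOC)cc2o1 | intermediate
19 | 2-(1-hydroxy-2-nitroethyl)-5,7-bis(methoxymethoxy)-4H-chromen-4-one (racemic) | O=[N+]([O-])CC(O)c1cc(=O)c2c(OCOC)cc(OCOC)cc2o1 | intermediate (not isolated)
20 | methanesulfonate of 19 (racemic) | CS(=O)(=O)OC(C[N+](=O)[O-])c1cc(=O)c2c(OCOC)cc(OCOC)cc2o1 | intermediate (not isolated)
21 | (E)-5,7-bis(methoxymethoxy)-2-(2-nitroethenyl)-4H-chromen-4-one | O=[N+]([O-])/C=C/c1cc(=O)c2c(OCOC)cc(OCOC)cc2o1 | intermediate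
22 | ring C nitro ketone: cyclohexanone with C13=O, C12 bearing the labdanylmethyl arm (configuration as in the target), C1' chromonyl and C6' nitro (C1', C6' undefined) | C=C1[C@@H](O[Si](C)(C)C(C)(C)C)C[C@@H]2[C@](C)(CCC[C@@]2(C)C(=O)OCC[Si](C)(C)C)[C@H]1C[C@@H]1C(=O)CCC([N+](=O)[O-])C1c1cc(=O)c2c(OCOC)cc(OCOC)cc2o1 | intermediate
23 | C13 enol triflate of 22 (C13=C14; C1', C6' undefined) | C=C1[C@@H](O[Si](C)(C)C(C)(C)C)C[C@@H]2[C@](C)(CCC[C@@]2(C)C(=O)OCC[Si](C)(C)C)[C@H]1C[C@@H]1C(OS(=O)(=O)C(F)(F)F)=CCC([N+](=O)[O-])C1c1cc(=O)c2c(OCOC)cc(OCOC)cc2o1 | intermediate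
24 | 13-methyl cyclohexene with C6' nitro and C1' chromonyl (C1', C6' undefined) | C=C1[C@@H](O[Si](C)(C)C(C)(C)C)C[C@@H]2[C@](C)(CCC[C@@]2(C)C(=O)OCC[Si](C)(C)C)[C@H]1C[C@@H]1C(C)=CCC([N+](=O)[O-])C1c1cc(=O)c2c(OCOC)cc(OCOC)cc2o1 | intermediate
25 | ring C ketone: 2-chromonyl-3-(labdanylmethyl)-4-methylcyclohex-4-en-1-one (C6'=O; C1' undefined) | C=C1[C@@H](O[Si](C)(C)C(C)(C)C)C[C@@H]2[C@](C)(CCC[C@@]2(C)C(=O)OCC[Si](C)(C)C)[C@H]1C[C@@H]1C(C)=CCC(=O)C1c1cc(=O)c2c(OCOC)cc(OCOC)cc2o1 | intermediate
26 | C6' enol triflate: cyclohexa-1,4-diene with C6'–OTf and C1'–chromonyl | C=C1[C@@H](O[Si](C)(C)C(C)(C)C)C[C@@H]2[C@](C)(CCC[C@@]2(C)C(=O)OCC[Si](C)(C)C)[C@H]1C[C@@H]1C(C)=CCC(OS(=O)(=O)C(F)(F)F)=C1c1cc(=O)c2c(OCOC)cc(OCOC)cc2o1 | intermediate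
27 | dimethyl squarate | COC1=C(OC)C(=O)C1=O | starting material
28 | 4-hydroxy-2,3-dimethoxycyclobut-2-en-1-one | COC1=C(OC)C(O)C1=O | intermediate (not isolated)
29 | methyl semisquarate (3-methoxycyclobut-3-ene-1,2-dione) | COC1=CC(=O)C1=O | intermediate
30 | 4-(cyclohexadienyl)-4-hydroxy-3-methoxycyclobut-2-en-1-one (carbinol epimers) | C=C1[C@@H](O[Si](C)(C)C(C)(C)C)C[C@@H]2[C@](C)(CCC[C@@]2(C)C(=O)OCC[Si](C)(C)C)[C@H]1C[C@@H]1C(C)=CCC(C2(O)C(OC)=CC2=O)=C1c1cc(=O)c2c(OCOC)cc(OCOC)cc2o1 | intermediate
31 | (Z)-dienylketene from ring opening of 30 | C=C1[C@@H](O[Si](C)(C)C(C)(C)C)C[C@@H]2[C@](C)(CCC[C@@]2(C)C(=O)OCC[Si](C)(C)C)[C@H]1C[C@@H]1C(C)=CCC(/C(O)=C(OC)\C=C=O)=C1c1cc(=O)c2c(OCOC)cc(OCOC)cc2o1 | intermediate (not isolated)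
32 | 5'-hydroxy-4'-methoxycyclohexa-3',5'-dien-2'-one fused at quaternary C1' (dienol) | C=C1[C@@H](O[Si](C)(C)C(C)(C)C)C[C@@H]2[C@](C)(CCC[C@@]2(C)C(=O)OCC[Si](C)(C)C)[C@H]1C[C@@H]1C(C)=CCC2=C(O)C(OC)=CC(=O)[C@@]12c1cc(=O)c2c(OCOC)cc(OCOC)cc2o1 | intermediate (not isolated)
33 | fully protected dichrostachine E (7-O-TBS, 5,7-di-O-MOM, TMSE ester) | C=C1[C@@H](O[Si](C)(C)C(C)(C)C)C[C@@H]2[C@](C)(CCC[C@@]2(C)C(=O)OCC[Si](C)(C)C)[C@H]1C[C@@H]1C(C)=CC[C@H]2C(=O)C(OC)=CC(=O)[C@@]12c1cc(=O)c2c(OCOC)cc(OCOC)cc2o1 | intermediate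
34 | 5,7-di-O-(methoxymethyl) dichrostachine E | C=C1[C@@H](O)C[C@@H]2[C@](C)(CCC[C@@]2(C)C(=O)O)[C@H]1C[C@@H]1C(C)=CC[C@H]2C(=O)C(OC)=CC(=O)[C@@]12c1cc(=O)c2c(OCOC)cc(OCOC)cc2o1 | intermediate
35 | dichrostachine E | C=C1[C@@H](O)C[C@@H]2[C@](C)(CCC[C@@]2(C)C(=O)O)[C@H]1C[C@@H]1C(C)=CC[C@H]2C(=O)C(OC)=CC(=O)[C@@]12c1cc(=O)c2c(O)cc(O)cc2o1 | target

**Step count**

Total steps: 24. Longest linear sequence: 19 (steps 1–10, 15–19, 21–24).

**Steps most likely to fail**

1. Step 21 (Proposed new method). The alkenylchromium species may add too slowly to a ketone-type carbonyl, so that protonolysis of the carbon–metal bond or reductive self-coupling of the semisquarate wins. Fallback by known chemistry, from 26 back to 30: stannylation of 26 with Me3SnSnMe3, Pd(PPh3)4 and LiCl in dioxane at 80 °C should give the alkenylstannane F1. Iododestannylation with I2 in CH2Cl2 at 0 °C should give the alkenyl iodide F2. Iodine–lithium exchange with t-BuLi (2 equiv) in THF/Et2O at −100 °C is expected to outrun attack on the vinylogous-ester carbonyl of the chromone. Immediate addition of the alkenyllithium to 29 at −100 to −78 °C, the classical entry to 4-alkenyl-4-hydroxycyclobutenones, returns to 30.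

2. Step 15. Dienamine formation from the α'-branched vinyl ketone may be slow, so that polymerisation of the vinyl ketone or amine-induced oligomerisation of the nitroalkene competes, and the catalyst may discriminate the C12 faces poorly next to the chiral labdane. Fallback, from 14 back to 22: 14 is converted with TMSOTf and Et3N (CH2Cl2, 0 °C) into the (Z)-2-(trimethylsilyloxy)diene F3. Thermal Diels–Alder reaction of F3 with 21 in toluene at 60 °C, with regiochemistry fixed by the silyloxy group, should give the silyl enol ether cycloadduct F4. Hydrolysis with 0.5 M HCl in THF at 0 °C gives 22. C12 is then no longer catalyst-controlled, and the two C12 epimers would have to be separated by chromatography.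

3. Step 22. Closure onto the fully substituted C1' may be slow, so that the ketene is trapped by the hydroxyl group after equilibration of the ring-opened forms (lactonisation), or facial selectivity at C1' erodes at the temperature required. Fallback, from 30 back to 33: the tertiary carbinol is silylated (TESOTf, 2,6-lutidine, CH2Cl2, −78 °C) to the triethylsilyl ether F5. The silyloxy group cannot lactonise and rotates outward reliably. Thermolysis in toluene at 110 °C, the silyloxy variant of the same ring expansion, should give the silyl dienol ether F6. Mild desilylation (AcOH/H2O/THF, 0 °C) lets it ketonise at C6' to 33.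

**Further compounds**

F1 | step 21 | C6' trimethylstannyl diene (stannane in place of the triflate of 26) | C=C1[C@@H](O[Si](C)(C)C(C)(C)C)C[C@@H]2[C@](C)(CCC[C@@]2(C)C(=O)OCC[Si](C)(C)C)[C@H]1C[C@@H]1C(C)=CCC([Sn](C)(C)C)=C1c1cc(=O)c2c(OCOC)cc(OCOC)cc2o1
F2 | step 21 | C6' alkenyl iodide | C=C1[C@@H](O[Si](C)(C)C(C)(C)C)C[C@@H]2[C@](C)(CCC[C@@]2(C)C(=O)OCC[Si](C)(C)C)[C@H]1C[C@@H]1C(C)=CCC(I)=C1c1cc(=O)c2c(OCOC)cc(OCOC)cc2o1
F3 | step 15 | (Z)-13-(trimethylsilyloxy)-16-norlabda-8(17),12,14-triene (2-silyloxydiene of 14) | C=C1[C@@H](O[Si](C)(C)C(C)(C)C)C[C@@H]2[C@](C)(CCC[C@@]2(C)C(=O)OCC[Si](C)(C)C)[C@H]1C/C=C(\O[Si](C)(C)C)C=C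
F4 | step 15 | Diels–Alder adduct, C13 trimethylsilyl enol ether of 22 (C12, C1', C6' undefined) | C=C1[C@@H](O[Si](C)(C)C(C)(C)C)C[C@@H]2[C@](C)(CCC[C@@]2(C)C(=O)OCC[Si](C)(C)C)[C@H]1CC1C(O[Si](C)(C)C)=CCC([N+](=O)[O-])C1c1cc(=O)c2c(OCOC)cc(OCOC)cc2o1
F5 | step 22 | triethylsilyl ether of 30 (carbinol epimers) | C=C1[C@@H](O[Si](C)(C)C(C)(C)C)C[C@@H]2[C@](C)(CCC[C@@]2(C)C(=O)OCC[Si](C)(C)C)[C@H]1C[C@@H]1C(C)=CCC(C2(O[Si](CC)(CC)CC)C(OC)=CC2=O)=C1c1cc(=O)c2c(OCOC)cc(OCOC)cc2o1
F6 | step 22 | 5'-triethylsilyloxy dienone (silyl ether of 32) | C=C1[C@@H](O[Si](C)(C)C(C)(C)C)C[C@@H]2[C@](C)(CCC[C@@]2(C)C(=O)OCC[Si](C)(C)C)[C@H]1C[C@@H]1C(C)=CCC2=C(O[Si](CC)(CC)CC)C(OC)=CC(=O)[C@@]12c1cc(=O)c2c(OCOC)cc(OCOC)cc2o1
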